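## Analysis of the target

CNP0296164.1 (49) is a briarane: a cyclohexene (ring A: C1, C10, C11, C12, C13, C14) is trans-fused through C1 and C10 to a ten-membered carbocycle (C1 to C10), and a γ-lactone (C7–O–C19(=O)–C17–C8) is fused to that ring at C7–C8. The numbering used throughout is: C1 quaternary fusion carbon (methyl C15), C2 (OAc), C3, C4, C5 (methyl C16)=C6 (Cl), C7 (lactone O), C8 (tertiary OH), C9 (OH), C10 (fusion CH), C11 (methyl C20), C12 (OAc), C13=C14, C17 (methyl C18) and C19 (lactone carbonyl). There are nine stereocentres (1S,2S,7R,8R,9S,10S,11R,12R,17R). On ring A, C9, C15 and C20 lie on one face and the C2 branch and the C12 acetate on the other. Along the chain the C7 and C9 oxygens are 1,3-anti, and on the lactone the C8 hydroxyl and C18 are cis to C6 and trans to C9. The C5=C6 alkene is tetrasubstituted, with C4 cis to C7 and chlorine cis to C16. The sensitive groups are the allylic acetate at C12, the β-hydroxy lactone (retro-aldol, dehydration, acyl shift to O9) and the vinyl chloride, whose geometry cannot be corrected once set. The synthesis is hard because the quaternary C1 is flanked by the stereocentres C2 and C10 at a ring fusion, because a ten-membered ring has to be closed, and because C7, C8 and C9 form a contiguous oxygenated triad around a tertiary carbinol. The strategy rests on ring A: a quaternary C1 next to C10, a carbon substituent (C9) on C10 and the C13=C14 alkene allylic to C1 are exactly what a [3,3] shift of an ester enolate leaves behind when the allylic oxygen sat on C13.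

## Retrosynthetic reasoning

49 back to 46. The two acetates are put on last, because an allylic acetate at C12 would ionise under the palladium conditions of the ring closure. C2 and C12 therefore travel as triethylsilyl ethers and C9 as a tert-butyldimethylsilyl ether; the forward sequence is removal of the two triethylsilyl groups (47), acetylation (48) and removal of the last silyl group.

46 back to 44. The ten-membered ring is cut at C4–C5. This is the one ring bond that can be made from the C3=C4 vinyl group carried since 17, and cutting here lets the chloroalkene arrive with its geometry fixed in an acyclic enol triflate. The forward reaction is an anti-Markovnikov hydroboration of the vinyl group and an intramolecular B-alkyl Suzuki–Miyaura coupling at C5, which must close a medium ring with retention of alkene geometry.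

44 back to 42. The lactone is cut at C8–C17. Forming this bond from an enolate tethered through O7 makes the tertiary carbinol and C17 in one step, puts the lactone on the correct oxygen without competition from O9, and delivers carbon rather than oxygen to C8, which is what the relative configuration at C7/C8 demands. The forward reaction is an intramolecular Reformatsky addition to the C8 ketone.

42 back to 31 and 35. The C7–C8 bond is cut as an aldol between the α-alkoxymethyl ketone 31 and the enal 35; the C8 oxygen is carried as a benzylic ether so that it can be unmasked and oxidised alone. This disconnection joins the two halves in one step and creates C7. C9 is then set by reduction of the C9 ketone (38 to 39) under control of the C8 ether, before C8 itself is taken to the ketone (41 to 42).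

31 back to 24. The C8–C9 bond is cut between the carboxyl carbon of 24 (via amide 26) and a one-carbon alkoxymethyl nucleophile from 29; this turns the carboxyl group left by the rearrangement directly into the C9 ketone with C8 attached.

24 back to 21. This is the key disconnection: the C1–C10 bond of ring A is cut and the C13–O bond restored, which gives the δ-lactone 21 with a Z-alkenyl chain on C13. Nothing else makes the crowded C1–C10 bond with both configurations fixed by centres that are easy to set (C13 and the alkene geometry). The forward reaction is the ring contraction of the silyl ketene acetal of 21.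

21 back to 9 and 17. The lactone is opened to hydroxy ester 20 and the C13–C14 bond is cut between aldehyde 9 and the alkenyl iodide 17. The forward addition must give the 12,13-syn alcohol, so it is run under chelation control by the C12 oxygen.

9, 17, 35 and 29 back to purchasable compounds. 9 comes from 1 and 2 by a syn-selective crotylation that sets C11 and C12 (3), followed by chain-end oxidation. 17 comes from 10 by carbometalation–iodination (12), which fixes the Z geometry, oxidation (13), addition of 14 and resolution (16), which sets C2. 35 comes from 32 through the enol triflate 33, which fixes the C5=C6 geometry, and 29 comes from 27 and 28.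

## Alternatives that were turned down

Alternative 1: The ten-membered ring would be closed at C6–C7 by a nickel-catalysed, chromium-mediated addition of an α-chloroalkenyl metal, generated at the C–I bond of a 1-chloro-1-iodoalkene terminus, to a C7 aldehyde, giving the carbinol A1. In its favour, the coupling tolerates esters and acetates, leaves the C–Cl bond alone, and makes the C7 oxygen and the ring in one step. As a ring closure it is at least as strong as the Suzuki closure used here, which has to join an alkylborane to a hindered tetrasubstituted triflate. Against it for this target: the precursor of A1 needs a tetrasubstituted 1-chloro-1-iodoalkene of defined geometry, which is much harder to secure than the chelation-controlled enol triflate 33. An α-haloalkenyl metal can also lose halide by α-elimination. C7 would be set during macrocyclisation by ring conformation, not by a reagent. The alternative says nothing about ring A and C1, so the hardest carbon has to be solved elsewhere. In exchange for a less comfortable ring closure, the chosen strategy sets C1 and C10 by chirality transfer and C7 before the ring exists.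

Alternative 2: Ring A would be made by a catalytic asymmetric Diels–Alder reaction that forms C1–C14 and C10–C11 under a chiral oxazaborolidinium Lewis acid and gives the silyl enol ether A2. In its favour, two bonds, the quaternary C1 and up to three stereocentres appear in one catalytic step; on step economy for ring A it is clearly stronger than the thirteen steps needed here to reach 21. Against it for this target: the diene must carry its methyl group Z to give the cis C20/C9 relationship, and Z-dienes reach the s-cis conformation poorly and react sluggishly with a trisubstituted dienophile. A2 also has oxygen at C12 at the ketone level and no C13=C14 alkene, so a dehydrogenation and a stereoselective reduction must follow. C2 must then be created by addition to a neopentyl aldehyde with no controlling neighbour. The chosen strategy is longer, but it delivers C1, C2, C10, C11 and C12 with their relationships fixed and the C13=C14 alkene already in place.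

Alternative 3: The ten-membered ring would be revealed, not closed, by ozonolysis of a tetrasubstituted C2=C8 alkene in a tricyclic precursor, giving the 2,8-diketone A3. In its favour, there is no entropically difficult macrocyclisation, and the two new carbonyl groups appear exactly at the carbons that need oxygen; on ring formation it is stronger than the chosen route. Against it: A3 carries three ketones (C2, C8, C12) that must be told apart and reduced or alkylated stereoselectively in a flexible ring. The 2,8-diketone can close back by transannular aldol reaction. The propionate unit must be added to the C8 ketone from outside with only ring conformation as control. The tricyclic precursor, with its chloroalkene in a seven-membered ring, is itself a long synthesis. The chosen strategy keeps C2 as a protected alcohol of known configuration from the start and builds C8 and C17 by an intramolecular, tethered addition.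

Key step: step 14

## Remarks before the steps

- Assumption: the sense of induction of the chiral phosphoric acid in step 1 and of the isopinocampheyl boron enolate in step 21 is taken from the usual transition-state models; in each case the reagent antipode meant is the one that delivers the face stated.
- Abbreviations: TES = triethylsilyl; TBS = tert-butyldimethylsilyl; PMB = 4-methoxybenzyl; Tf = trifluoromethanesulfonyl; Ipc = isopinocampheyl (from (−)-α-pinene); 9-BBN = 9-borabicyclo[3.3.1]nonane; DDQ = 2,3-dichloro-5,6-dicyano-1,4-benzoquinone; DMP = 1,1,1-triacetoxy-1,1-dihydro-1,2-benziodoxol-3(1H)-one; dppf = 1,1'-bis(diphenylphosphino)ferrocene.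
- RA = the (1S,2S,5R,6R)-2,6-dimethyl-5-(triethylsilyloxy)-2-[(1S)-1-(triethylsilyloxy)prop-2-en-1-yl]cyclohex-3-en-1-yl group (ring A of 24, attached through C10).
- Atom numbers C1 to C20 are those defined in the analysis.

## Route

Step 1
Reactants: 1 2,2-dimethoxyacetaldehyde; 2 (Z)-crotylboronic acid pinacol ester
Product: 3 (2S,3R)-1,1-dimethoxy-3-methylpent-4-en-2-ol
Conditions: (S)-3,3'-bis(2,4,6-triisopropylphenyl)-1,1'-binaphthyl-2,2'-diyl hydrogen phosphate (5 mol %), 4 Å MS, toluene, −30 °C
Reagents that add atoms: none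
Why: Brønsted-acid-catalysed allylboration through a closed chair transition state; the Z-crotyl geometry gives the syn C11-methyl/C12-hydroxyl pair and the chiral phosphate directs the crotyl group to the Si face of the aldehyde, which sets C11 and C12.

Step 2
Reactants: 3 (2S,3R)-1,1-dimethoxy-3-methylpent-4-en-2-ol
Product: 4 triethyl{[(2S,3R)-1,1-dimethoxy-3-methylpent-4-en-2-yl]oxy}silane
Conditions: Et3SiCl, imidazole, DMF, 0 °C
Reagents that add atoms: chlorotriethylsilane, CC[Si](Cl)(CC)CC
Why: Standard silylation of a secondary alcohol; the triethylsilyl ether is chosen so that it can be cleaved at the end in the presence of a tert-butyldimethylsilyl ether.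

Step 3
Reactants: 4 triethyl{[(2S,3R)-1,1-dimethoxy-3-methylpent-4-en-2-yl]oxy}silane
Product: 6 (3R,4S)-5,5-dimethoxy-3-methyl-4-(triethylsilyloxy)pentan-1-ol, via alkylborane 5 (not isolated)
Conditions: 9-BBN, THF, 0 °C → rt; then NaOH, H2O2, 0 °C
Reagents that add atoms: hydrogen peroxide, OO
Why: Anti-Markovnikov hydroboration–oxidation of the only alkene gives the primary alcohol (C9); no stereocentre is touched.

Step 4
Reactants: 6 (3R,4S)-5,5-dimethoxy-3-methyl-4-(triethylsilyloxy)pentan-1-ol
Product: 7 (3R,4S)-5,5-dimethoxy-3-methyl-4-(triethylsilyloxy)pentanoic acid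
Conditions: 2,2,6,6-tetramethylpiperidin-1-oxyl (cat.), NaClO2, NaOCl (cat.), MeCN/pH 6.7 phosphate buffer, 35 °C
Reagents that add atoms: sodium chlorite, [Na+].[O-]Cl=O
Why: Nitroxyl-catalysed oxidation with chlorite as terminal oxidant takes a primary alcohol to the acid at buffered pH, which the acetal and the silyl ether tolerate.

Step 5
Reactants: 7 (3R,4S)-5,5-dimethoxy-3-methyl-4-(triethylsilyloxy)pentanoic acid
Product: 8 methyl (3R,4S)-5,5-dimethoxy-3-methyl-4-(triethylsilyloxy)pentanoate
Conditions: MeI, K2CO3, DMF, 0 °C → rt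
Reagents that add atoms: iodomethane, CI
Why: O-Alkylation of the carboxylate; the ester keeps C9 at the acid oxidation level and is inert to the organozinc reagent of step 12.

Step 6
Reactants: 8 methyl (3R,4S)-5,5-dimethoxy-3-methyl-4-(triethylsilyloxy)pentanoate
Product: 9 methyl (3R,4S)-3-methyl-5-oxo-4-(triethylsilyloxy)pentanoate
Conditions: Et3SiOTf, 2,6-lutidine, CH2Cl2, 0 °C; then H2O
Reagents that add atoms: water, O
Why: Silyl triflate and a hindered pyridine convert the dimethyl acetal into a pyridinium N,O-acetal that water hydrolyses to the aldehyde; the medium stays non-acidic, so the silyl ether and the α-stereocentre C12 are preserved.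

Step 7
Reactants: 10 prop-2-yn-1-ol
Product: 12 (Z)-3-iodo-2-methylprop-2-en-1-ol, via alkenylmagnesium alkoxide 11 (not isolated)
Conditions: MeMgBr (2.2 equiv), CuI (10 mol %), THF, −10 °C → rt; then I2, −78 → 0 °C
Reagents that add atoms: methylmagnesium bromide, C[Mg]Br; iodine, II
Why: Copper-catalysed anti-carbomagnesiation of the propargylic alkoxide gives a chelated alkenylmagnesium with the metal cis to the CH2O group; iodinolysis with retention fixes the Z geometry of the future C14=C1 alkene.

Step 8
Reactants: 12 (Z)-3-iodo-2-methylprop-2-en-1-ol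
Product: 13 (Z)-3-iodo-2-methylprop-2-enal
Conditions: MnO2, CH2Cl2, rt
Reagents that add atoms: none
Why: Allylic oxidation with MnO2 stops at the aldehyde and does not isomerise the alkene.

Step 9
Reactants: 13 (Z)-3-iodo-2-methylprop-2-enal; 14 vinylmagnesium bromide
Product: 15 rac-(1Z)-1-iodo-2-methylpenta-1,4-dien-3-ol
Conditions: THF, −78 °C
Reagents that add atoms: none
Why: Grignard 1,2-addition to the enal creates C2 (racemic) together with the C3=C4 vinyl group; the vinyl iodide is inert at −78 °C.

Step 10
Reactants: 15 rac-(1Z)-1-iodo-2-methylpenta-1,4-dien-3-ol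
Product: 16 (1Z,3S)-1-iodo-2-methylpenta-1,4-dien-3-ol
Conditions: Ti(Oi-Pr)4, L-(+)-diisopropyl tartrate, t-BuOOH (0.6 equiv), 4 Å MS, CH2Cl2, −20 °C
Reagents that add atoms: none
Why: Sharpless kinetic resolution: with the L-(+)-tartrate the R alcohol is epoxidised at its vinyl group much faster, so the S alcohol (C2 of the target) is recovered; the Z-iodoalkene is a poor substrate for the titanium catalyst.

Step 11
Reactants: 16 (1Z,3S)-1-iodo-2-methylpenta-1,4-dien-3-ol
Product: 17 triethyl{[(1Z,3S)-1-iodo-2-methylpenta-1,4-dien-3-yl]oxy}silane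
Conditions: Et3SiCl, imidazole, DMF, 0 °C
Reagents that add atoms: chlorotriethylsilane, CC[Si](Cl)(CC)CC
Why: Standard silylation; protects C2–OH through the organometallic and enolate steps.

Step 12
Reactants: 17 triethyl{[(1Z,3S)-1-iodo-2-methylpenta-1,4-dien-3-yl]oxy}silane; 9 methyl (3R,4S)-3-methyl-5-oxo-4-(triethylsilyloxy)pentanoate
Product: 20 methyl (3R,4S,5S,6Z,8S)-5-hydroxy-3,7-dimethyl-4,8-bis(triethylsilyloxy)deca-6,9-dienoate, via alkenyllithium 18 (not isolated), via alkenylzinc bromide 19 (not isolated)
Conditions: t-BuLi (2.1 equiv), Et2O, −78 °C; ZnBr2 (1.5 equiv), −78 → 0 °C; then 9, toluene, −78 → −20 °C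
Reagents that add atoms: none
Why: Iodine–lithium exchange and transmetalation to zinc proceed with retention of the Z geometry; the zinc halide chelates the aldehyde oxygen and the α-silyloxy oxygen in a non-coordinating solvent, so the alkenyl group adds to the face away from the C11 branch (chelate model) and gives the 12,13-syn alcohol (C13 S).

Step 13
Reactants: 20 methyl (3R,4S,5S,6Z,8S)-5-hydroxy-3,7-dimethyl-4,8-bis(triethylsilyloxy)deca-6,9-dienoate
Product: 21 (4R,5S,6S)-4-methyl-6-[(1Z,3S)-2-methyl-3-(triethylsilyloxy)penta-1,4-dien-1-yl]-5-(triethylsilyloxy)tetrahydro-2H-pyran-2-one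
Conditions: 1,8-diazabicyclo[5.4.0]undec-7-ene (0.2 equiv), toluene, 80 °C
Reagents that add atoms: none
Why: Base-catalysed intramolecular transesterification closes the δ-lactone and is driven by loss of methanol; C10 carries no stereocentre and no β-leaving group, so nothing can epimerise or eliminate.

Step 14
Reactants: 21 (4R,5S,6S)-4-methyl-6-[(1Z,3S)-2-methyl-3-(triethylsilyloxy)penta-1,4-dien-1-yl]-5-(triethylsilyloxy)tetrahydro-2H-pyran-2-one
Product: 24 (1S,2S,5R,6R)-2,6-dimethyl-5-(triethylsilyloxy)-2-[(1S)-1-(triethylsilyloxy)prop-2-en-1-yl]cyclohex-3-ene-1-carboxylic acid, via silyl ketene acetal 22 (not isolated), via trimethylsilyl ester 23 (not isolated)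
Conditions: LiN(i-Pr)2, Me3SiCl/Et3N, THF, −78 °C → rt; toluene, 110 °C; then 0.5 M citric acid (aq.), THF, 0 °C
Reagents that add atoms: none
Why: Deprotonation at C10 and O-silylation give the cyclic silyl ketene acetal 22, which on heating undergoes a concerted suprafacial [3,3] sigmatropic shift (Ireland–Claisen rearrangement): C10 bonds to C1 while the C13–O bond breaks and the C13=C14 alkene appears, giving silyl ester 23 and, after hydrolysis, acid 24. The closest known reaction type is the ester enolate Claisen ring contraction of 6-alkenyl δ-lactones to cyclohex-3-enecarboxylic acids. Ring A closes as a six-membered carbocycle by bonding of the exocyclic alkene terminus C1 to the ring ketene acetal carbon C10; because C10 and C13 are tied by the C11–C12 bridge the six-atom array can only take a boat (bicyclo[2.2.2]octane-like) shape, so there is no chair/boat competition. C10 is set by chirality transfer from C13: the new bond forms on the lactone face that carries the alkenyl group, which places C9 cis to the C11 methyl and trans to the C12 silyloxy group (10S). C1 is set by the Z geometry of C14=C1 inside this boat: the methyl group (trans to C13) ends cis to C9 and the C2 branch (cis to C13) ends trans to it (1S). The step needs site selectivity (C10–H2 is the only enolisable position and there is no β-leaving group), O- rather than C-silylation (in situ trapping with Me3SiCl/Et3N) and retention of alkene geometry, all of which the cyclic substrate provides; C2, C11 and C12 are spectators.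

Step 15
Reactants: 24 (1S,2S,5R,6R)-2,6-dimethyl-5-(triethylsilyloxy)-2-[(1S)-1-(triethylsilyloxy)prop-2-en-1-yl]cyclohex-3-ene-1-carboxylic acid
Product: 26 RA–C(=O)N(OMe)Me [N-methoxy-N-methylamide of 24], via acid chloride 25 (not isolated)
Conditions: 1-chloro-N,N,2-trimethylprop-1-en-1-amine, CH2Cl2, 0 °C; then MeNH(OMe)·HCl, Et3N, 0 °C → rt
Reagents that add atoms: N,O-dimethylhydroxylamine hydrochloride, CNOC.Cl
Why: The hindered acid is activated as its chloride under neutral conditions (α-chloroenamine), which the silyl ethers tolerate, and acylates the hydroxylamine; C10 stays configurationally intact because no ketene-forming base is present before the amine is added.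

Step 16
Reactants: 27 4-methoxybenzyl alcohol; 28 tributyl(iodomethyl)stannane
Product: 29 tributyl{[(4-methoxybenzyl)oxy]methyl}stannane
Conditions: NaH, THF/DMF, 0 °C → rt
Reagents that add atoms: none
Why: Williamson etherification at the iodomethyl carbon gives the precursor of an α-alkoxymethyl anion.

Step 17
Reactants: 26 RA–C(=O)N(OMe)Me; 29 tributyl{[(4-methoxybenzyl)oxy]methyl}stannane
Product: 31 RA–C(=O)CH2OPMB [2-(4-methoxybenzyloxy)-1-RA-ethan-1-one], via alkoxymethyllithium 30 (not isolated)
Conditions: 29, n-BuLi, THF, −78 °C; then 26, −78 → −40 °C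
Reagents that add atoms: none
Why: Tin–lithium exchange gives the α-alkoxymethyllithium, which adds once to the N-methoxy-N-methylamide because the chelated tetrahedral intermediate survives until work-up; this forms C8–C9 with C9 as a ketone and C8 already oxygenated.

Step 18
Reactants: 32 ethyl 2-chloro-3-oxobutanoate
Product: 33 ethyl (2E)-2-chloro-3-(trifluoromethylsulfonyloxy)but-2-enoate
Conditions: Tf2O, aq. LiOH, toluene, 5 °C
Reagents that add atoms: trifluoromethanesulfonic anhydride, O=S(=O)(OS(=O)(=O)C(F)(F)F)C(F)(F)F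
Why: O-Sulfonylation of the lithium-chelated Z-enolate of the β-keto ester places the triflate cis to the ester, so chlorine is cis to the methyl group; this fixes the C5=C6 geometry of the target.

Step 19
Reactants: 33 ethyl (2E)-2-chloro-3-(trifluoromethylsulfonyloxy)but-2-enoate
Product: 34 (2E)-3-chloro-4-hydroxybut-2-en-2-yl trifluoromethanesulfonate
Conditions: (i-Bu)2AlH (2.2 equiv), CH2Cl2, −78 °C
Reagents that add atoms: none
Why: Hydride reduction of the ester to the allylic alcohol; the vinyl triflate and vinyl chloride are inert at −78 °C and the geometry is kept.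

Step 20
Reactants: 34 (2E)-3-chloro-4-hydroxybut-2-en-2-yl trifluoromethanesulfonate
Product: 35 (2E)-3-chloro-4-oxobut-2-en-2-yl trifluoromethanesulfonate
Conditions: DMP, NaHCO3, CH2Cl2, 0 °C
Reagents that add atoms: none
Why: Buffered periodinane oxidation gives the enal (C7) without isomerising the alkene; the aldehyde is used without storage.

Step 21
Reactants: 31 RA–C(=O)CH2OPMB; 35 (2E)-3-chloro-4-oxobut-2-en-2-yl trifluoromethanesulfonate
Product: 37 (2R,3R,4E)-4-chloro-3-hydroxy-2-(4-methoxybenzyloxy)-1-RA-5-(trifluoromethylsulfonyloxy)hex-4-en-1-one, via boron enolate 36 (not isolated)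
Conditions: (+)-Ipc2BOTf, i-Pr2NEt, CH2Cl2, −78 °C; then 35, −78 → −20 °C; H2O2, MeOH, pH 7 buffer, 0 °C
Reagents that add atoms: none
Why: Boron aldol reaction: the ketone can enolise only at C8 and gives the Z enolate, whose closed chair transition state leads to the 7,8-syn adduct; the isopinocampheyl ligands direct the enolate to the Re face of the enal (C7 R), and since the nearest substrate stereocentre is remote from the aldehyde, reagent control is expected to dominate.

Step 22
Reactants: 37 (2R,3R,4E)-4-chloro-3-hydroxy-2-(4-methoxybenzyloxy)-1-RA-5-(trifluoromethylsulfonyloxy)hex-4-en-1-one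
Product: 38 (2R,3R,4E)-3-(2-bromopropanoyloxy)-4-chloro-2-(4-methoxybenzyloxy)-1-RA-5-(trifluoromethylsulfonyloxy)hex-4-en-1-one (both epimers at the CHBr carbon)
Conditions: 2-bromopropanoyl bromide, pyridine, CH2Cl2, −40 → 0 °C
Reagents that add atoms: 2-bromopropanoyl bromide, CC(Br)C(Br)=O
Why: Acylation of the only free hydroxyl puts the future C17–C19 unit on O7; the CHBr centre needs no control because it becomes an enolate carbon in step 27.

Step 23
Reactants: 38 (2R,3R,4E)-3-(2-bromopropanoyloxy)-4-chloro-2-(4-methoxybenzyloxy)-1-RA-5-(trifluoromethylsulfonyloxy)hex-4-en-1-one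
Product: 39 (1S,2S,3R,4E)-3-(2-bromopropanoyloxy)-4-chloro-2-(4-methoxybenzyloxy)-1-RA-5-(trifluoromethylsulfonyloxy)hex-4-en-1-ol
Conditions: Zn(BH4)2, Et2O, −40 → −20 °C
Reagents that add atoms: none
Why: Chelation-controlled ketone reduction: zinc bridges the C9 carbonyl and the C8 benzylic ether oxygen and hydride enters from the side of H8, giving the 8,9-anti alcohol, that is C9 S and 1,3-anti to O7; attack anti to the quaternary C1 on the C10 side points the same way.

Step 24
Reactants: 39 (1S,2S,3R,4E)-3-(2-bromopropanoyloxy)-4-chloro-2-(4-methoxybenzyloxy)-1-RA-5-(trifluoromethylsulfonyloxy)hex-4-en-1-ol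
Product: 40 (1S,2R,3R,4E)-3-(2-bromopropanoyloxy)-1-(tert-butyldimethylsilyloxy)-4-chloro-2-(4-methoxybenzyloxy)-1-RA-5-(trifluoromethylsulfonyloxy)hex-4-ene
Conditions: t-BuMe2SiOTf, 2,6-lutidine, CH2Cl2, −78 → 0 °C
Reagents that add atoms: tert-butyldimethylsilyl trifluoromethanesulfonate, CC(C)(C)[Si](C)(C)OS(=O)(=O)C(F)(F)F
Why: A silyl triflate silylates the hindered C9 hydroxyl; the tert-butyldimethylsilyl ether is chosen to outlast the triethylsilyl ethers at the end and blocks acyl migration from O7.

Step 25
Reactants: 40 (1S,2R,3R,4E)-3-(2-bromopropanoyloxy)-1-(tert-butyldimethylsilyloxy)-4-chloro-2-(4-methoxybenzyloxy)-1-RA-5-(trifluoromethylsulfonyloxy)hex-4-ene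
Product: 41 (1S,2R,3R,4E)-3-(2-bromopropanoyloxy)-1-(tert-butyldimethylsilyloxy)-4-chloro-1-RA-5-(trifluoromethylsulfonyloxy)hex-4-en-2-ol
Conditions: DDQ, CH2Cl2/pH 7 buffer (10:1), 0 °C
Reagents that add atoms: none
Why: Oxidative cleavage of the 4-methoxybenzyl ether frees only the C8 hydroxyl; silyl ethers, the bromo ester, the vinyl triflate and the alkenes are inert to the buffered quinone.

Step 26
Reactants: 41 (1S,2R,3R,4E)-3-(2-bromopropanoyloxy)-1-(tert-butyldimethylsilyloxy)-4-chloro-1-RA-5-(trifluoromethylsulfonyloxy)hex-4-en-2-ol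
Product: 42 (1S,3R,4E)-3-(2-bromopropanoyloxy)-1-(tert-butyldimethylsilyloxy)-4-chloro-1-RA-5-(trifluoromethylsulfonyloxy)hex-4-en-2-one
Conditions: DMP, NaHCO3, CH2Cl2, 0 °C
Reagents that add atoms: none
Why: Buffered periodinane oxidation of the secondary C8 alcohol gives the ketone under non-basic conditions, so the acidic C7–H is not epimerised; the product is used at once.

Step 27
Reactants: 42 (1S,3R,4E)-3-(2-bromopropanoyloxy)-1-(tert-butyldimethylsilyloxy)-4-chloro-1-RA-5-(trifluoromethylsulfonyloxy)hex-4-en-2-one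
Product: 44 (3R,4S,5R)-5-[(1E)-1-chloro-2-(trifluoromethylsulfonyloxy)prop-1-en-1-yl]-4-hydroxy-3-methyl-4-[(S)-RA(tert-butyldimethylsilyloxy)methyl]dihydrofuran-2(3H)-one, via samarium enolate 43 (not isolated)
Conditions: SmI2 (2.2 equiv), THF, −78 °C; then aq. NH4Cl
Reagents that add atoms: none
Why: Intramolecular Reformatsky reaction: two-electron reduction of the C–Br bond gives a trivalent samarium ester enolate that adds to the C8 ketone through a five-membered transition state tethered by O7. Of the two ketone rotamers the one with the C9 branch beside H7 rather than beside the chloroalkenyl group is favoured, so the new hydroxyl ends cis to C6 (the C8 configuration of the target). The C18 methyl is expected anti to the C9 branch, which is also the expected more stable C17 epimer.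

Step 28
Reactants: 44 (3R,4S,5R)-5-[(1E)-1-chloro-2-(trifluoromethylsulfonyloxy)prop-1-en-1-yl]-4-hydroxy-3-methyl-4-[(S)-RA(tert-butyldimethylsilyloxy)methyl]dihydrofuran-2(3H)-one
Product: 46 (1S,2S,7R,8S,9S,10S,11R,12R,17R)-9-(tert-butyldimethylsilyloxy)-6-chloro-8-hydroxy-2,12-bis(triethylsilyloxy)briara-5,13-dien-19,7-olide (C4 cis to C7 on C5=C6), via alkylborane 45 (not isolated)
Conditions: 9-BBN (2.5 equiv), THF, 0 °C → rt; H2O; then slow addition to PdCl2(dppf) (20 mol %), AsPh3, Cs2CO3, DMF/THF/H2O, 50 °C, 1 mM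
Reagents that add atoms: none
Why: 9-BBN hydroborates only the terminal C3=C4 alkene (the C13=C14 alkene next to the quaternary carbon and the tetrasubstituted chloroalkene are too hindered); the B-alkyl Suzuki–Miyaura coupling then forms C4–C5 at the enol triflate with retention of geometry under high dilution, closing the ten-membered ring, while the C–Cl bond does not undergo oxidative addition to zerovalent palladium under these conditions.

Step 29
Reactants: 46 (1S,2S,7R,8S,9S,10S,11R,12R,17R)-9-(tert-butyldimethylsilyloxy)-6-chloro-8-hydroxy-2,12-bis(triethylsilyloxy)briara-5,13-dien-19,7-olide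
Product: 47 (1S,2S,7R,8S,9S,10S,11R,12R,17R)-9-(tert-butyldimethylsilyloxy)-6-chloro-2,8,12-trihydroxybriara-5,13-dien-19,7-olide
Conditions: HF·pyridine, pyridine, THF, 0 °C
Reagents that add atoms: none
Why: Buffered fluoride cleaves the two triethylsilyl ethers much faster than the hindered tert-butyldimethylsilyl ether on C9, freeing exactly the two hydroxyls that are to be acetylated.

Step 30
Reactants: 47 (1S,2S,7R,8S,9S,10S,11R,12R,17R)-9-(tert-butyldimethylsilyloxy)-6-chloro-2,8,12-trihydroxybriara-5,13-dien-19,7-olide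
Product: 48 (1S,2S,7R,8S,9S,10S,11R,12R,17R)-2,12-diacetoxy-9-(tert-butyldimethylsilyloxy)-6-chloro-8-hydroxybriara-5,13-dien-19,7-olide
Conditions: Ac2O, pyridine, 4-(dimethylamino)pyridine (cat.), CH2Cl2, 0 °C → rt
Reagents that add atoms: acetic anhydride, CC(=O)OC(C)=O
Why: Acylation of the two secondary alcohols; the tertiary C8 hydroxyl, flanked by a quaternary centre and the silyl ether, does not react under these mild conditions.

Step 31
Reactants: 48 (1S,2S,7R,8S,9S,10S,11R,12R,17R)-2,12-diacetoxy-9-(tert-butyldimethylsilyloxy)-6-chloro-8-hydroxybriara-5,13-dien-19,7-olide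
Product: 49 CNP0296164.1 [(1S,2S,7R,8R,9S,10S,11R,12R,17R)-2,12-diacetoxy-6-chloro-8,9-dihydroxybriara-5,13-dien-19,7-olide]
Conditions: HF·pyridine, THF, rt
Reagents that add atoms: none
Why: Fluoride-mediated cleavage of the last silyl ether; the medium is weakly acidic, so the acetates, the lactone and the β-hydroxy lactone unit are not opened or shifted.

## Compound list

1 | 2,2-dimethoxyacetaldehyde | COC(OC)C=O | starting material
2 | (Z)-crotylboronic acid pinacol ester | C/C=C\CB1OC(C)(C)C(C)(C)O1 | starting material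
3 | (2S,3R)-1,1-dimethoxy-3-methylpent-4-en-2-ol | COC(OC)[C@@H](O)[C@H](C)C=C | intermediate
4 | triethyl{[(2S,3R)-1,1-dimethoxy-3-methylpent-4-en-2-yl]oxy}silane | COC(OC)[C@@H](O[Si](CC)(CC)CC)[C@H](C)C=C | intermediate
5 | 9-[(3R,4S)-5,5-dimethoxy-3-methyl-4-(triethylsilyloxy)pentyl]-9-borabicyclo[3.3.1]nonane (not isolated) | COC(OC)[C@@H](O[Si](CC)(CC)CC)[C@H](C)CCB1C2CCCC1CCC2 | intermediate
6 | (3R,4S)-5,5-dimethoxy-3-methyl-4-(triethylsilyloxy)pentan-1-ol | COC(OC)[C@@H](O[Si](CC)(CC)CC)[C@H](C)CCO | intermediate
7 | (3R,4S)-5,5-dimethoxy-3-methyl-4-(triethylsilyloxy)pentanoic acid | COC(OC)[C@@H](O[Si](CC)(CC)CC)[C@H](C)CC(=O)O | intermediate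
8 | methyl (3R,4S)-5,5-dimethoxy-3-methyl-4-(triethylsilyloxy)pentanoate | COC(OC)[C@@H](O[Si](CC)(CC)CC)[C@H](C)CC(=O)OC | intermediate
9 | methyl (3R,4S)-3-methyl-5-oxo-4-(triethylsilyloxy)pentanoate | O=C[C@@H](O[Si](CC)(CC)CC)[C@H](C)CC(=O)OC | intermediate
10 | prop-2-yn-1-ol (propargyl alcohol) | C#CCO | starting material
11 | bromo[(1Z)-3-(bromomagnesiooxy)-2-methylprop-1-en-1-yl]magnesium (not isolated) | Br[Mg]/C=C(/C)CO[Mg]Br | intermediate
12 | (Z)-3-iodo-2-methylprop-2-en-1-ol | I/C=C(/C)CO | intermediate
13 | (Z)-3-iodo-2-methylprop-2-enal | I/C=C(/C)C=O | intermediate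
14 | vinylmagnesium bromide | C=C[Mg]Br | starting material
15 | rac-(1Z)-1-iodo-2-methylpenta-1,4-dien-3-ol | I/C=C(/C)C(O)C=C | intermediate
16 | (1Z,3S)-1-iodo-2-methylpenta-1,4-dien-3-ol | I/C=C(/C)[C@@H](O)C=C | intermediate
17 | triethyl{[(1Z,3S)-1-iodo-2-methylpenta-1,4-dien-3-yl]oxy}silane | I/C=C(/C)[C@@H](O[Si](CC)(CC)CC)C=C | intermediate
18 | [(1Z,3S)-2-methyl-3-(triethylsilyloxy)penta-1,4-dien-1-yl]lithium (not isolated) | [Li]/C=C(/C)[C@@H](O[Si](CC)(CC)CC)C=C | intermediate
19 | bromo[(1Z,3S)-2-methyl-3-(triethylsilyloxy)penta-1,4-dien-1-yl]zinc (not isolated) | Br[Zn]/C=C(/C)[C@@H](O[Si](CC)(CC)CC)C=C | intermediate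
20 | methyl (3R,4S,5S,6Z,8S)-5-hydroxy-3,7-dimethyl-4,8-bis(triethylsilyloxy)deca-6,9-dienoate | COC(=O)C[C@@H](C)[C@H](O[Si](CC)(CC)CC)[C@@H](O)/C=C(/C)[C@@H](O[Si](CC)(CC)CC)C=C | intermediate
21 | (4R,5S,6S)-4-methyl-6-[(1Z,3S)-2-methyl-3-(triethylsilyloxy)penta-1,4-dien-1-yl]-5-(triethylsilyloxy)tetrahydro-2H-pyran-2-one | O=C1C[C@@H](C)[C@H](O[Si](CC)(CC)CC)[C@@H](O1)/C=C(/C)[C@@H](O[Si](CC)(CC)CC)C=C | intermediate
22 | silyl ketene acetal of 21: 6-(trimethylsilyloxy)-3,4-dihydro-2H-pyran with C9=C10, other centres as in 21 (not isolated) | C[Si](C)(C)OC1=C[C@@H](C)[C@H](O[Si](CC)(CC)CC)[C@@H](O1)/C=C(/C)[C@@H](O[Si](CC)(CC)CC)C=C | intermediate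
23 | trimethylsilyl ester of 24 (not isolated) | C[Si](C)(C)OC(=O)[C@H]1[C@@H](C)[C@H](O[Si](CC)(CC)CC)C=C[C@]1(C)[C@@H](O[Si](CC)(CC)CC)C=C | intermediate
24 | (1S,2S,5R,6R)-2,6-dimethyl-5-(triethylsilyloxy)-2-[(1S)-1-(triethylsilyloxy)prop-2-en-1-yl]cyclohex-3-ene-1-carboxylic acid | OC(=O)[C@H]1[C@@H](C)[C@H](O[Si](CC)(CC)CC)C=C[C@]1(C)[C@@H](O[Si](CC)(CC)CC)C=C | intermediate
25 | acid chloride of 24, RA–C(=O)Cl (not isolated) | ClC(=O)[C@H]1[C@@H](C)[C@H](O[Si](CC)(CC)CC)C=C[C@]1(C)[C@@H](O[Si](CC)(CC)CC)C=C | intermediate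
26 | N-methoxy-N-methylamide of 24, RA–C(=O)N(OMe)Me | CON(C)C(=O)[C@H]1[C@@H](C)[C@H](O[Si](CC)(CC)CC)C=C[C@]1(C)[C@@H](O[Si](CC)(CC)CC)C=C | intermediate
27 | 4-methoxybenzyl alcohol | COc1ccc(CO)cc1 | starting material
28 | tributyl(iodomethyl)stannane | CCCC[Sn](CCCC)(CCCC)CI | starting material
29 | tributyl{[(4-methoxybenzyl)oxy]methyl}stannane | CCCC[Sn](CCCC)(CCCC)COCc1ccc(OC)cc1 | intermediate
30 | {[(4-methoxybenzyl)oxy]methyl}lithium (not isolated) | [Li]COCc1ccc(OC)cc1 | intermediate
31 | 2-(4-methoxybenzyloxy)-1-RA-ethan-1-one | COc1ccc(COCC(=O)[C@H]2[C@@H](C)[C@H](O[Si](CC)(CC)CC)C=C[C@]2(C)[C@@H](O[Si](CC)(CC)CC)C=C)cc1 | intermediate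
32 | ethyl 2-chloro-3-oxobutanoate | CCOC(=O)C(Cl)C(C)=O | starting material
33 | ethyl (2E)-2-chloro-3-(trifluoromethylsulfonyloxy)but-2-enoate | CCOC(=O)/C(Cl)=C(/C)OS(=O)(=O)C(F)(F)F | intermediate
34 | (2E)-3-chloro-4-hydroxybut-2-en-2-yl trifluoromethanesulfonate | OC/C(Cl)=C(/C)OS(=O)(=O)C(F)(F)F | intermediate
35 | (2E)-3-chloro-4-oxobut-2-en-2-yl trifluoromethanesulfonate | O=C/C(Cl)=C(/C)OS(=O)(=O)C(F)(F)F | intermediate
36 | (Z)-diisopinocampheylboron enolate of 31 (not isolated) | COc1ccc(CO/C=C(\OB([C@H]3C[C@H]4C[C@H](C4(C)C)[C@@H]3C)[C@H]3C[C@H]4C[C@H](C4(C)C)[C@@H]3C)[C@H]2[C@@H](C)[C@H](O[Si](CC)(CC)CC)C=C[C@]2(C)[C@@H](O[Si](CC)(CC)CC)C=C)cc1 | intermediate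
37 | (2R,3R,4E)-4-chloro-3-hydroxy-2-(4-methoxybenzyloxy)-1-RA-5-(trifluoromethylsulfonyloxy)hex-4-en-1-one (C7 R, C8 R) | FC(F)(F)S(=O)(=O)O/C(C)=C(/Cl)[C@H](O)[C@@H](OCc1ccc(OC)cc1)C(=O)[C@H]2[C@@H](C)[C@H](O[Si](CC)(CC)CC)C=C[C@]2(C)[C@@H](O[Si](CC)(CC)CC)C=C | intermediate
38 | 2-bromopropanoate of 37 at O7 (both CHBr epimers) | FC(F)(F)S(=O)(=O)O/C(C)=C(/Cl)[C@H](OC(=O)C(C)Br)[C@@H](OCc1ccc(OC)cc1)C(=O)[C@H]2[C@@H](C)[C@H](O[Si](CC)(CC)CC)C=C[C@]2(C)[C@@H](O[Si](CC)(CC)CC)C=C | intermediate
39 | (1S,2S,3R,4E)-3-(2-bromopropanoyloxy)-4-chloro-2-(4-methoxybenzyloxy)-1-RA-5-(trifluoromethylsulfonyloxy)hex-4-en-1-ol (C9 S) | FC(F)(F)S(=O)(=O)O/C(C)=C(/Cl)[C@H](OC(=O)C(C)Br)[C@@H](OCc1ccc(OC)cc1)[C@@H](O)[C@H]2[C@@H](C)[C@H](O[Si](CC)(CC)CC)C=C[C@]2(C)[C@@H](O[Si](CC)(CC)CC)C=C | intermediate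
40 | tert-butyldimethylsilyl ether of 39 at O9 | FC(F)(F)S(=O)(=O)O/C(C)=C(/Cl)[C@H](OC(=O)C(C)Br)[C@@H](OCc1ccc(OC)cc1)[C@@H](O[Si](C)(C)C(C)(C)C)[C@H]2[C@@H](C)[C@H](O[Si](CC)(CC)CC)C=C[C@]2(C)[C@@H](O[Si](CC)(CC)CC)C=C | intermediate
41 | (1S,2R,3R,4E)-3-(2-bromopropanoyloxy)-1-(tert-butyldimethylsilyloxy)-4-chloro-1-RA-5-(trifluoromethylsulfonyloxy)hex-4-en-2-ol | FC(F)(F)S(=O)(=O)O/C(C)=C(/Cl)[C@H](OC(=O)C(C)Br)[C@@H](O)[C@@H](O[Si](C)(C)C(C)(C)C)[C@H]2[C@@H](C)[C@H](O[Si](CC)(CC)CC)C=C[C@]2(C)[C@@H](O[Si](CC)(CC)CC)C=C | intermediate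
42 | (1S,3R,4E)-3-(2-bromopropanoyloxy)-1-(tert-butyldimethylsilyloxy)-4-chloro-1-RA-5-(trifluoromethylsulfonyloxy)hex-4-en-2-one | FC(F)(F)S(=O)(=O)O/C(C)=C(/Cl)[C@H](OC(=O)C(C)Br)C(=O)[C@@H](O[Si](C)(C)C(C)(C)C)[C@H]2[C@@H](C)[C@H](O[Si](CC)(CC)CC)C=C[C@]2(C)[C@@H](O[Si](CC)(CC)CC)C=C | intermediate
43 | diiodosamarium ester enolate of 42 (not isolated) | FC(F)(F)S(=O)(=O)O/C(C)=C(/Cl)[C@H](OC(O[Sm](I)I)=CC)C(=O)[C@@H](O[Si](C)(C)C(C)(C)C)[C@H]2[C@@H](C)[C@H](O[Si](CC)(CC)CC)C=C[C@]2(C)[C@@H](O[Si](CC)(CC)CC)C=C | intermediate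
44 | (3R,4S,5R)-5-[(1E)-1-chloro-2-(trifluoromethylsulfonyloxy)prop-1-en-1-yl]-4-hydroxy-3-methyl-4-[(S)-RA(tert-butyldimethylsilyloxy)methyl]dihydrofuran-2(3H)-one | FC(F)(F)S(=O)(=O)O/C(C)=C(/Cl)[C@@H]1OC(=O)[C@H](C)[C@@]1(O)[C@@H](O[Si](C)(C)C(C)(C)C)[C@H]2[C@@H](C)[C@H](O[Si](CC)(CC)CC)C=C[C@]2(C)[C@@H](O[Si](CC)(CC)CC)C=C | intermediate
45 | B-alkyl-9-borabicyclo[3.3.1]nonane from 44 (boron on C4; not isolated) | FC(F)(F)S(=O)(=O)O/C(C)=C(/Cl)[C@@H]1OC(=O)[C@H](C)[C@@]1(O)[C@@H](O[Si](C)(C)C(C)(C)C)[C@H]2[C@@H](C)[C@H](O[Si](CC)(CC)CC)C=C[C@]2(C)[C@@H](O[Si](CC)(CC)CC)CCB3C4CCCC3CCC4 | intermediate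
46 | (1S,2S,7R,8S,9S,10S,11R,12R,17R)-9-(tert-butyldimethylsilyloxy)-6-chloro-8-hydroxy-2,12-bis(triethylsilyloxy)briara-5,13-dien-19,7-olide | CC[Si](CC)(CC)O[C@H]1CC/C(C)=C(/Cl)[C@@H]2OC(=O)[C@H](C)[C@@]2(O)[C@@H](O[Si](C)(C)C(C)(C)C)[C@H]2[C@@H](C)[C@H](O[Si](CC)(CC)CC)C=C[C@@]21C | intermediate
47 | (1S,2S,7R,8S,9S,10S,11R,12R,17R)-9-(tert-butyldimethylsilyloxy)-6-chloro-2,8,12-trihydroxybriara-5,13-dien-19,7-olide | O[C@H]1CC/C(C)=C(/Cl)[C@@H]2OC(=O)[C@H](C)[C@@]2(O)[C@@H](O[Si](C)(C)C(C)(C)C)[C@H]2[C@@H](C)[C@H](O)C=C[C@@]21C | intermediate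
48 | (1S,2S,7R,8S,9S,10S,11R,12R,17R)-2,12-diacetoxy-9-(tert-butyldimethylsilyloxy)-6-chloro-8-hydroxybriara-5,13-dien-19,7-olide | CC(=O)O[C@H]1CC/C(C)=C(/Cl)[C@@H]2OC(=O)[C@H](C)[C@@]2(O)[C@@H](O[Si](C)(C)C(C)(C)C)[C@H]2[C@@H](C)[C@H](OC(C)=O)C=C[C@@]21C | intermediate
49 | CNP0296164.1, (1S,2S,7R,8R,9S,10S,11R,12R,17R)-2,12-diacetoxy-6-chloro-8,9-dihydroxybriara-5,13-dien-19,7-olide | CC(=O)O[C@H]1CC/C(C)=C(/Cl)[C@@H]2OC(=O)[C@H](C)[C@@]2(O)[C@@H](O)[C@H]2[C@@H](C)[C@H](OC(C)=O)C=C[C@@]21C | target

## Step count and least certain steps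

Total step count: 31. Longest linear sequence: 22 steps (steps 1 to 6, 12 to 15, 17 and 21 to 31).

Step 14 (key step). What is most likely to go wrong is slow or incomplete rearrangement with decomposition of the ketene acetal on prolonged heating. The enforced boat has to create a quaternary centre with the bulky C2 branch on the alkene terminus, and competing C-silylation would remove material before the shift. Fallback: build the same C1–C10 bond through an acyclic chair transition state and close ring A afterwards by metathesis. The fallback sets out from 9 and 17 and comes back at 24. Wittig methylenation of 9 (Ph3P=CH2, THF, −78 → 0 °C) gives methyl (3R,4R)-3-methyl-4-(triethylsilyloxy)hex-5-enoate F1, and saponification (LiOH, THF/H2O) gives (3R,4R)-3-methyl-4-(triethylsilyloxy)hex-5-enoic acid F2. Iodine–lithium exchange on 17 (t-BuLi, Et2O, −78 °C, through 18) and trapping with paraformaldehyde gives (2Z,4S)-3-methyl-4-(triethylsilyloxy)hexa-2,5-dien-1-ol F3. Carbodiimide esterification (N,N'-dicyclohexylcarbodiimide, 4-(dimethylamino)pyridine) joins the two as the allylic ester F4. Ireland–Claisen rearrangement (LiN(i-Pr)2, THF/HMPA, Me3SiCl, −78 °C → rt, then aqueous work-up) is run so that the C11 branch sits cis to the silyloxy group of the ketene acetal; in the chair this places the C11 branch equatorial and the C2 branch of the Z-alkene axial, which is the C1/C10 relationship of 24, and gives the seco acid F5. In this acyclic case the face selectivity relative to C2 and C11 has to come from allylic strain and is less secure than in the ring contraction. Ring-closing metathesis of F5 with RuCl2(=CHPh)(PCy3)(H2IMes) (second-generation Grubbs catalyst, CH2Cl2, 40 °C) joins the C13 and C14 vinyl groups in the only six-membered mode and gives 24.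

Step 12. What is most likely to go wrong is loss of chelation control. A silyl ether is a weak donor, and if the zinc does not bridge the two oxygens the alkenyl group adds by the open, non-chelated pathway and gives the 12,13-anti alcohol. Fallback: set C13 by hydride instead of by the carbon nucleophile. It sets out from 20 (as the C13 epimer mixture) and comes back at 20. Oxidation (DMP, NaHCO3, CH2Cl2) gives methyl (3R,4S,6Z,8S)-3,7-dimethyl-5-oxo-4,8-bis(triethylsilyloxy)deca-6,9-dienoate F6. 1,2-Reduction of this α-silyloxy enone under non-chelating conditions (NaBH4, CeCl3·7H2O, MeOH, −78 °C; Luche reduction) delivers hydride anti to the silyloxy group and gives the syn alcohol 20.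

Step 21. What is most likely to go wrong is poor facial selectivity at C7. The isopinocampheyl ligands have to discriminate the faces of an unhindered enal, the ketone is hindered and α-oxygenated, and a mismatched substrate bias cannot be excluded. Fallback: move the chirality from the enolate metal to a Lewis acid on the aldehyde. It sets out from 31 and comes back at 37. Silylation (Me3SiOTf, Et3N, CH2Cl2, 0 °C) gives the (Z)-trimethylsilyl enol ether F7. A Mukaiyama aldol reaction of F7 with 35 is then run in propionitrile at −78 °C, promoted by the B-butyl oxazaborolidinone prepared from N-(p-toluenesulfonyl)-(S)-tryptophan and butylboronic acid; the catalyst antipode is chosen for the Re face of the enal. Mild acidic work-up then gives 37. In this open transition state the 7,8-syn relationship is less assured than in the boron aldol and would have to be checked before step 23.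

Step 27. What is most likely to go wrong is reduction at the wrong site. Electron transfer to the α-acyloxy ketone can cleave the C7–O bond in competition with reduction of the C–Br bond, and the C17 configuration is not rigorously predictable. Fallback: generate the ester enolate by conjugate hydride addition instead of by one-electron reduction. It sets out from 40 and comes back at 44. Dehydrobromination (1,8-diazabicyclo[5.4.0]undec-7-ene, CH2Cl2, 0 °C) gives the O7 acrylate F8. Oxidative removal of the 4-methoxybenzyl group (DDQ, CH2Cl2/pH 7 buffer) gives the C8 alcohol F9, and oxidation (DMP, NaHCO3) gives the keto acrylate F10. Reductive aldol cyclisation of F10 with [(Ph3P)CuH]6 (toluene, −40 → 0 °C) adds hydride to the acrylate terminus, which creates the C18 methyl group, and the copper enolate closes onto the C8 ketone to give 44.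

Step 28. What is most likely to go wrong is slow transmetalation and ring closure at the hindered tetrasubstituted alkenylpalladium centre, so that protodeboronation, β-hydride elimination or intermolecular coupling to oligomers takes over. Fallback: replace the boron-to-palladium transfer, which needs aqueous base, by a base-free alkylzinc. It sets out from 44 and comes back at 46. Hydroboration–oxidation (9-BBN, THF; then NaBO3·4H2O) gives the C4 primary alcohol F11. Iodination (I2, PPh3, imidazole, CH2Cl2, 0 °C) gives the C4 iodide F12. Zinc insertion into the C–I bond (Zn dust, LiCl, THF, 25 °C) is followed by an intramolecular Negishi coupling with the enol triflate (PdCl2(dppf), THF, slow addition, 50 °C), which closes the ring to 46.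

## Further compounds

F1 | step 14 | methyl (3R,4R)-3-methyl-4-(triethylsilyloxy)hex-5-enoate | C=C[C@@H](O[Si](CC)(CC)CC)[C@H](C)CC(=O)OC
F2 | step 14 | (3R,4R)-3-methyl-4-(triethylsilyloxy)hex-5-enoic acid | C=C[C@@H](O[Si](CC)(CC)CC)[C@H](C)CC(=O)O
F3 | step 14 | (2Z,4S)-3-methyl-4-(triethylsilyloxy)hexa-2,5-dien-1-ol | OC/C=C(/C)[C@@H](O[Si](CC)(CC)CC)C=C
F4 | step 14 | (2Z,4S)-3-methyl-4-(triethylsilyloxy)hexa-2,5-dien-1-yl (3R,4R)-3-methyl-4-(triethylsilyloxy)hex-5-enoate | C=C[C@@H](O[Si](CC)(CC)CC)[C@H](C)CC(=O)OC/C=C(/C)[C@@H](O[Si](CC)(CC)CC)C=C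
F5 | step 14 | seco acid of 24 with C13 and C14 as two vinyl groups (configuration as in the SMILES) | C=C[C@@H](O[Si](CC)(CC)CC)[C@H](C)[C@H](C(=O)O)[C@](C)(C=C)[C@@H](O[Si](CC)(CC)CC)C=C
F6 | step 12 | methyl (3R,4S,6Z,8S)-3,7-dimethyl-5-oxo-4,8-bis(triethylsilyloxy)deca-6,9-dienoate | COC(=O)C[C@@H](C)[C@H](O[Si](CC)(CC)CC)C(=O)/C=C(/C)[C@@H](O[Si](CC)(CC)CC)C=C
F7 | step 21 | (Z)-trimethylsilyl enol ether of 31 | COc1ccc(CO/C=C(\O[Si](C)(C)C)[C@H]2[C@@H](C)[C@H](O[Si](CC)(CC)CC)C=C[C@]2(C)[C@@H](O[Si](CC)(CC)CC)C=C)cc1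
F8 | step 27 | O7 acrylate analogue of 40 | FC(F)(F)S(=O)(=O)O/C(C)=C(/Cl)[C@H](OC(=O)C=C)[C@@H](OCc1ccc(OC)cc1)[C@@H](O[Si](C)(C)C(C)(C)C)[C@H]2[C@@H](C)[C@H](O[Si](CC)(CC)CC)C=C[C@]2(C)[C@@H](O[Si](CC)(CC)CC)C=C
F9 | step 27 | O7 acrylate analogue of 41 (C8 alcohol) | FC(F)(F)S(=O)(=O)O/C(C)=C(/Cl)[C@H](OC(=O)C=C)[C@@H](O)[C@@H](O[Si](C)(C)C(C)(C)C)[C@H]2[C@@H](C)[C@H](O[Si](CC)(CC)CC)C=C[C@]2(C)[C@@H](O[Si](CC)(CC)CC)C=C
F10 | step 27 | O7 acrylate analogue of 42 (C8 ketone) | FC(F)(F)S(=O)(=O)O/C(C)=C(/Cl)[C@H](OC(=O)C=C)C(=O)[C@@H](O[Si](C)(C)C(C)(C)C)[C@H]2[C@@H](C)[C@H](O[Si](CC)(CC)CC)C=C[C@]2(C)[C@@H](O[Si](CC)(CC)CC)C=C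
F11 | step 28 | C4 primary alcohol from 44 | FC(F)(F)S(=O)(=O)O/C(C)=C(/Cl)[C@@H]1OC(=O)[C@H](C)[C@@]1(O)[C@@H](O[Si](C)(C)C(C)(C)C)[C@H]2[C@@H](C)[C@H](O[Si](CC)(CC)CC)C=C[C@]2(C)[C@@H](O[Si](CC)(CC)CC)CCO
F12 | step 28 | C4 primary iodide from F11 | FC(F)(F)S(=O)(=O)O/C(C)=C(/Cl)[C@@H]1OC(=O)[C@H](C)[C@@]1(O)[C@@H](O[Si](C)(C)C(C)(C)C)[C@H]2[C@@H](C)[C@H](O[Si](CC)(CC)CC)C=C[C@]2(C)[C@@H](O[Si](CC)(CC)CC)CCI
A1 | alternative 1 | ten-membered C7 carbinol from the C6–C7 closure (C8 trimethylsilyl ether, C9 triethylsilyl ether, methyl propanoate side chain on C8, 2,12-diacetate) | CC(=O)O[C@H]1CC/C(C)=C(/Cl)[C@H](O)[C@@](O[Si](C)(C)C)([C@@H](C)C(=O)OC)[C@@H](O[Si](CC)(CC)CC)[C@H]2[C@@H](C)[C@H](OC(C)=O)C=C[C@@]21C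
A2 | alternative 2 | methyl 6-formyl-2,6-dimethyl-3-(tert-butyldimethylsilyloxy)cyclohex-3-ene-1-carboxylate (ring A silyl enol ether, configuration as in the SMILES) | O=C[C@@]1(C)CC=C(O[Si](C)(C)C(C)(C)C)[C@H](C)[C@@H]1C(=O)OC
A3 | alternative 3 | ten-membered 2,8-diketone with the cis chloroalkene, 7,9-bis(tert-butyldimethylsilyl) ethers and the ring A enone | O=C1CC/C(C)=C(/Cl)[C@H](O[Si](C)(C)C(C)(C)C)C(=O)[C@@H](O[Si](C)(C)C(C)(C)C)[C@H]2[C@@H](C)C(=O)C=C[C@@]21C
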